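**Plan**

- Locants follow xanthane numbering. Half A (unprimed) is the hydroxylated cycloheptane with its cis-lactone; half B (primed) is the cycloheptene with the spiro-lactone. The connecting ring is C1–C2=C3–C11'–C13'–C5.
- Retrosynthesis: remove the acetyl (C4, C15) from C3 (alkenyl triflate, hence a C3 ketone) and the C13 methylene from lactone A. This leaves a Robinson ketol: carbinol C1 is β to the C3 ketone, and the spiro carbon C11' is α to both C3=O and the lactone-B carbonyl. Cut C1–C2 (aldol) and C11'–C13' (Michael) to reach an α-methylene cycloheptanone (A) and an α-acetyl lactone (B).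
- This order puts C13', not C3, on the convex face of lactone B, which is what the target needs.
- The two halves belong to opposite enantiomeric series of one keto lactone [(3aR,7S,8aR) and (3aS,7R,8aS)]. Both come from a single desymmetrised meso diol monoacetate: Johnson–Claisen at the free hydroxyl for A, Ireland–Claisen of the acetate for B.
- Forward ring order: cycloheptene (bought), then cis-lactone, then both halves elaborated, then the cyclohexane ring last by Michael/aldol annulation. After that: enol triflate and Stille for C2=C3 and the acetyl, lactone methylenation, acid unmasking.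
- Stereochemistry: C7/C8 and C7'/C8' from the enzymatic desymmetrisation relayed by suprafacial [3,3] shifts; C10/C10' by hydrogenation on the convex face; C11' by Michael addition on the convex face of lactone B; C5 and C1 by substrate control in the cycloheptanone (protonation, then reversible aldol to the trans-fused ketol).

Key step: step 15

Remark (assumption): the lipase is taken to give (1R,4S)-4-hydroxycyclohept-2-en-1-yl acetate; if it gives the antipode, the two Claisen modes of steps 3 and 8 are exchanged between the two series and nothing else changes.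

Remark (locants): in the bicyclic lactones, furanone positions 3/3a/4/5/6/7/8/8a correspond to C11/C7/C6/C5/C1/C10/C9/C8.

**Step 1**
Reactants: 1 cyclohepta-1,3-diene
Product: 3 cis-cyclohept-2-ene-1,4-diol (meso), via endoperoxide 2 (not isolated)
Conditions: O2, TPP (cat.), hν, CH2Cl2, 0 °C; then Zn, AcOH, 0 °C→rt
Reagents that add atoms: dioxygen, O=O
Why: Singlet-oxygen [4+2] cycloaddition to the cyclic diene followed by reductive O–O cleavage should give the 1,4-diol, the cis relationship being fixed by the bicyclic peroxide.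

**Step 2**
Reactants: 3 cis-cyclohept-2-ene-1,4-diol
Product: 4 (1R,4S)-4-hydroxycyclohept-2-en-1-yl acetate
Conditions: lipase (Pseudomonas cepacia, immobilised), vinyl acetate, MTBE, rt
Reagents that add atoms: vinyl acetate, CC(=O)OC=C
Why: Enzymatic desymmetrisation of a meso diol by enantiotopos-selective transesterification should fix both carbinol centres in one sense (see assumption).

**Step 3**
Reactants: 4 (1R,4S)-4-hydroxycyclohept-2-en-1-yl acetate
Product: 6 (3aS,8aR)-3,3a,6,7,8,8a-hexahydro-2H-cyclohepta[b]furan-2-one, via acetoxy ester 5 (not isolated)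
Conditions: MeC(OEt)3, EtCO2H (cat.), 140 °C (−EtOH); concentrate; K2CO3, MeOH, rt
Reagents that add atoms: triethyl orthoacetate, CC(OCC)(OCC)OCC
Why: The Johnson–Claisen rearrangement should transfer the configuration of the free carbinol suprafacially to C7 (new C–C bond cis to the acetoxy group), and methanolysis of the acetate lets the cis γ-hydroxy ester close to the cis-fused lactone.

**Step 4**
Reactants: 6 (3aS,8aR)-lactone
Product: 7 (3aS,8aR)-3,3a,8,8a-tetrahydro-2H-cyclohepta[b]furan-2,6(7H)-dione
Conditions: Rh2(cap)4 (1 mol%), t-BuOOH (aq., 5 equiv), K2CO3, CH2Cl2, rt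
Reagents that add atoms: tert-butyl hydroperoxide, CC(C)(C)OO
Why: In this radical allylic C–H oxidation the unhindered C1 methylene should be attacked in preference to the tertiary C7–H at the ring fusion, and the peroxide should enter at the less hindered allyl terminus, giving the conjugated enone.

**Step 5**
Reactants: 7 (3aS,8aR)-enone
Product: 10 (3aS,8aR)-7-methylidene-3,3a,8,8a-tetrahydro-2H-cyclohepta[b]furan-2,6(7H)-dione, via Mannich base 8 (not isolated), via methiodide 9 (not isolated)
Conditions: LDA (1.05 equiv), THF, −78 °C; CH2=NMe2+ I−, −78 °C→rt; then MeI, MeOH; aq. NaHCO3, CH2Cl2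
Reagents that add atoms: dimethyl(methylidene)ammonium iodide (Eschenmoser's salt), C=[N+](C)C.[I-]
Why: Kinetic α'-deprotonation of the enone at C10 (the lactone is less acidic), Mannich alkylation and quaternisation/E1cB elimination should give the exocyclic methylene, with no stereocentre formed.

**Step 6**
Reactants: 10 (3aS,8aR)-methylidene enone
Product: 11 (3aR,7S,8aR)-7-methylhexahydro-2H-cyclohepta[b]furan-2,6(3H)-dione
Conditions: H2 (1 atm), 10% Pd/C, EtOAc, rt
Reagents that add atoms: none
Why: Heterogeneous hydrogenation should saturate both alkenes and deliver hydrogen to C10 on the convex face (the side of H7/H8, opposite the cis-fused lactone), so the C14 methyl ends cis to the lactone oxygen.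

**Step 7**
Reactants: 11 (3aR,7S,8aR)-keto lactone
Product: 13 trimethyl{[(3aR,7S,8aR)-7-methyl-2,6-dioxooctahydro-2H-cyclohepta[b]furan-5-yl]methyl}ammonium iodide, via Mannich base 12 (not isolated)
Conditions: LDA (1.05 equiv), THF, −78 °C; CH2=NMe2+ I−; aqueous work-up; MeI, Et2O, rt
Reagents that add atoms: dimethyl(methylidene)ammonium iodide, C=[N+](C)C.[I-]; iodomethane, CI
Why: Kinetic enolisation at the C5 methylene rather than the C10 methine (so C10 is not epimerised) followed by Mannich alkylation and quaternisation should give a storable latent α-methylene ketone; the new C5 centre is lost in step 15.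

**Step 8**
Reactants: 4 (1R,4S)-4-hydroxycyclohept-2-en-1-yl acetate
Product: 17 (3aR,8aS)-3,3a,6,7,8,8a-hexahydro-2H-cyclohepta[b]furan-2-one, via silyl ketene acetal 14 (not isolated), via silyl ester 15 (not isolated), via hydroxy acid 16 (not isolated)
Conditions: LDA (2.3 equiv), TMSCl (3 equiv), THF, −78 °C→60 °C; then 1 M HCl, THF, rt
Reagents that add atoms: none
Why: Ireland–Claisen rearrangement of the acetate's silyl ketene acetal (the free hydroxyl is silylated in the same operation) should deliver the acetic acid unit suprafacially to the alkene carbon next to the silyloxy carbon, and acid work-up lactonises the cis γ-hydroxy acid to the enantiomer of 6.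

**Step 9**
Reactants: 17 (3aR,8aS)-lactone
Product: 18 (3aR,8aS)-3,3a,8,8a-tetrahydro-2H-cyclohepta[b]furan-2,6(7H)-dione
Conditions: Rh2(cap)4 (1 mol%), t-BuOOH (aq., 5 equiv), K2CO3, CH2Cl2, rt
Reagents that add atoms: tert-butyl hydroperoxide, CC(C)(C)OO
Why: Same allylic oxidation as step 4 in the enantiomeric series, with C1' methylene preferred over the tertiary C7'–H.

**Step 10**
Reactants: 18 (3aR,8aS)-enone
Product: 21 (3aR,8aS)-7-methylidene-3,3a,8,8a-tetrahydro-2H-cyclohepta[b]furan-2,6(7H)-dione, via Mannich base 19 (not isolated), via methiodide 20 (not isolated)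
Conditions: LDA (1.05 equiv), THF, −78 °C; CH2=NMe2+ I−; then MeI, MeOH; aq. NaHCO3, CH2Cl2
Reagents that add atoms: dimethyl(methylidene)ammonium iodide, C=[N+](C)C.[I-]
Why: Same kinetic α'-Mannich/elimination sequence as step 5.

**Step 11**
Reactants: 21 (3aR,8aS)-methylidene enone
Product: 22 (3aS,7R,8aS)-7-methylhexahydro-2H-cyclohepta[b]furan-2,6(3H)-dione
Conditions: H2 (1 atm), 10% Pd/C, EtOAc, rt
Reagents that add atoms: none
Why: As in step 6, hydrogen should add to C10' on the convex face, placing the C14' methyl cis to the lactone oxygen.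

**Step 12**
Reactants: 22 (3aS,7R,8aS)-keto lactone
Product: 23 (3aS,7R,8aS)-7-methyl-2-oxo-3,3a,4,7,8,8a-hexahydro-2H-cyclohepta[b]furan-6-yl trifluoromethanesulfonate
Conditions: KHMDS (1.05 equiv), THF, −78 °C; N-(5-chloro-2-pyridyl)bis(trifluoromethanesulfonimide), −78→0 °C
Reagents that add atoms: N-(5-chloro-2-pyridyl)bis(trifluoromethanesulfonimide), FC(F)(F)S(=O)(=O)N(c1ccc(Cl)cn1)S(=O)(=O)C(F)(F)F
Why: Kinetic deprotonation at the C5' methylene (not the C10' methine, not the lactone) and O-triflation should fix the C1'=C5' alkene position without touching C10'.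

**Step 13**
Reactants: 23 alkenyl triflate; 24 2-methyl-2-vinyl-1,3-dioxolane
Product: 26 (3aS,7R,8aS)-7-methyl-6-[2-(2-methyl-1,3-dioxolan-2-yl)ethyl]-3,3a,4,7,8,8a-hexahydro-2H-cyclohepta[b]furan-2-one, via alkylborane 25 (not isolated)
Conditions: 24, 9-BBN, THF, rt; then 23, Pd(dppf)Cl2 (5 mol%), AsPh3, Cs2CO3, DMF/H2O, rt→50 °C
Reagents that add atoms: none
Why: Anti-Markovnikov hydroboration and B-alkyl Suzuki–Miyaura coupling should attach the ketal-protected 3-oxobutyl chain at C1' with the alkene position kept and no stereocentre touched.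

**Step 14**
Reactants: 26 side-chain lactone
Product: 27 (3R,3aS,7R,8aS)-3-acetyl-7-methyl-6-[2-(2-methyl-1,3-dioxolan-2-yl)ethyl]-3,3a,4,7,8,8a-hexahydro-2H-cyclohepta[b]furan-2-one (C3 stereolabile, drawn as the trans isomer)
Conditions: LDA (1.1 equiv), THF, −78 °C; MeC(O)N(OMe)Me, −78→0 °C; aq. NH4Cl
Reagents that add atoms: N-methoxy-N-methylacetamide, CON(C)C(C)=O
Why: Claisen-type C-acylation of the lactone lithium enolate with a Weinreb amide should stop at the chelated tetrahedral adduct and release the β-keto lactone on work-up; the C11' configuration is labile and is reset in step 15.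

**Step 15**
Reactants: 13 ammonium iodide (half A); 27 β-keto lactone (half B)
Product: 30 ketol (C1–OH, C3=O; ring C1–C2–C3–C11'–C13'–C5 closed), via methylene ketone 28 (not isolated), via Michael adduct 29 (not isolated)
Conditions: Et3N (1.5 equiv), THF, 0 °C→rt; then LiHMDS (2.3 equiv, one equivalent is consumed by Et3NH+), −78→−40 °C; AcOH, −78 °C
Reagents that add atoms: none
Why: Et3N should trigger E1cB loss of NMe3 from 13 to give the exo-methylene ketone 28, to which the stabilised enolate of 27 adds through C11' at C13'; LiHMDS then removes a proton from the acetyl methyl (C2) and the lithium enolate adds to the C1 ketone. The closest known reaction is the Robinson annulation in its Mannich-methiodide form with a β-keto ester donor, stopped at the β-ketol. The ring closes by a 6-(enolendo)-exo-trig aldol addition. C11' is set by attack of C13' on the convex face of the cis-fused lactone B (anti to C6', cis to H7'), so both C11' epimers and the enol of 27 converge on one quaternary configuration. C5 is set by protonation of the C1/C5 enolate on the face opposite lactone A, which is also the cis-2,7 (pseudo-equatorial) arrangement relative to the C14 methyl; C1 is set by addition of C2 on the face opposite lactone A, C14 and C13', and the reversible lithium aldolate should settle on the trans-fused ketol with C2 equatorial and OH axial. The step needs Michael addition only at the enone and enolisation only at the acetyl methyl; the first is secured because lactone A carries no methylene yet, and the second because C11' is quaternary, the side-chain ketone is a dioxolane, and the base is used at low temperature.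

**Step 16**
Reactants: 30 ketol
Product: 31 C1 trimethylsilyl ether of 30
Conditions: 1-(trimethylsilyl)imidazole, CH2Cl2, rt
Reagents that add atoms: 1-(trimethylsilyl)imidazole, C[Si](C)(C)n1ccnc1
Why: Neutral silylation of the tertiary alcohol should block retro-aldol cleavage and alkoxide chemistry in the next step without enolising the ketone.

**Step 17**
Reactants: 31 silyl ether
Product: 32 C3 enol triflate (C2=C3) of 31
Conditions: KHMDS (1.05 equiv), THF, −78 °C; N-(5-chloro-2-pyridyl)bis(trifluoromethanesulfonimide), −78→−20 °C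
Reagents that add atoms: N-(5-chloro-2-pyridyl)bis(trifluoromethanesulfonimide), FC(F)(F)S(=O)(=O)N(c1ccc(Cl)cn1)S(=O)(=O)C(F)(F)F
Why: The C3 ketone can enolise only towards C2 (C11' is quaternary), so O-triflation of the potassium enolate should place the ring alkene at C2=C3; β-silyloxy enolates do not eliminate at this temperature.

**Step 18**
Reactants: 32 enol triflate
Product: 35 C11(13)-methylene lactone of 32, via Mannich base 33 (not isolated), via methiodide 34 (not isolated)
Conditions: LDA (1.2 equiv), THF, −78 °C; CH2=NMe2+ I−, −78→0 °C; then MeI, MeOH; aq. NaHCO3, CH2Cl2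
Reagents that add atoms: dimethyl(methylidene)ammonium iodide, C=[N+](C)C.[I-]
Why: At this stage the C11 methylene of lactone A is the only carbonyl α-position bearing hydrogen (lactone B is quaternary, C3 is an enol triflate, C4' is a ketal), so enolate Mannich alkylation and quaternisation/elimination should give the α-methylene lactone.

**Step 19**
Reactants: 35 methylene lactone triflate
Product: 37 target CNP0195550.1, via enol ether 36 (not isolated)
Conditions: tributyl(1-ethoxyvinyl)stannane, Pd(PPh3)4 (10 mol%), LiCl, CuI (cat.), DMF, 70 °C; then 1 M HCl, THF, 0 °C→rt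
Reagents that add atoms: tributyl(1-ethoxyvinyl)stannane, CCCC[Sn](CCCC)(CCCC)C(=C)OCC; water, O
Why: Stille coupling of the alkenyl triflate with an acetyl-anion equivalent followed by aqueous acid should hydrolyse the enol ether to the C4 methyl ketone (conjugated with C2=C3), cleave the dioxolane to the C4' ketone and remove the silyl ether, leaving every stereocentre untouched.

**Compound list**

1 | cyclohepta-1,3-diene | C1=CC=CCCC1 | starting material
2 | 6,7-dioxabicyclo[3.2.2]non-8-ene (meso endoperoxide) | O1[C@@H]2C=C[C@H](O1)CCC2 | intermediate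
3 | cis-cyclohept-2-ene-1,4-diol (meso) | O[C@@H]1C=C[C@H](O)CCC1 | intermediate
4 | (1R,4S)-4-hydroxycyclohept-2-en-1-yl acetate | O[C@@H]1C=C[C@H](OC(C)=O)CCC1 | intermediate
5 | ethyl 2-[(1S,7R)-7-acetoxycyclohept-2-en-1-yl]acetate | CCOC(=O)C[C@H]1C=CCCC[C@H]1OC(C)=O | intermediate
6 | (3aS,8aR)-3,3a,6,7,8,8a-hexahydro-2H-cyclohepta[b]furan-2-one (cis-fused) | O=C1C[C@H]2C=CCCC[C@H]2O1 | intermediate
7 | (3aS,8aR)-3,3a,8,8a-tetrahydro-2H-cyclohepta[b]furan-2,6(7H)-dione | O=C1C[C@H]2C=CC(=O)CC[C@H]2O1 | intermediate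
8 | 7-[(dimethylamino)methyl] derivative of 7 (C10 Mannich base; the new centre is drawn as formed anti to the lactone and is lost on elimination) | O=C1C[C@H]2C=CC(=O)[C@H](CN(C)C)C[C@H]2O1 | intermediate
9 | trimethylammonium iodide of 8 | O=C1C[C@H]2C=CC(=O)[C@H](C[N+](C)(C)C)C[C@H]2O1.[I-] | intermediate
10 | (3aS,8aR)-7-methylidene-3,3a,8,8a-tetrahydro-2H-cyclohepta[b]furan-2,6(7H)-dione | O=C1C[C@H]2C=CC(=O)C(=C)C[C@H]2O1 | intermediate
11 | (3aR,7S,8aR)-7-methylhexahydro-2H-cyclohepta[b]furan-2,6(3H)-dione (H7, H8, H10 all cis) | O=C1C[C@H]2CCC(=O)[C@@H](C)C[C@H]2O1 | intermediate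
12 | 5-[(dimethylamino)methyl] derivative of 11 (C5 Mannich base; the new centre is drawn as formed anti to the lactone and is lost in step 15) | O=C1C[C@H]2C[C@H](CN(C)C)C(=O)[C@@H](C)C[C@H]2O1 | intermediate
13 | trimethyl{[(3aR,7S,8aR)-7-methyl-2,6-dioxooctahydro-2H-cyclohepta[b]furan-5-yl]methyl}ammonium iodide | O=C1C[C@H]2C[C@H](C[N+](C)(C)C)C(=O)[C@@H](C)C[C@H]2O1.[I-] | intermediate
14 | (1R,4S)-4-(trimethylsilyloxy)cyclohept-2-en-1-yl 1-(trimethylsilyloxy)vinyl ether (silyl ketene acetal) | C[Si](C)(C)O[C@@H]1C=C[C@H](OC(=C)O[Si](C)(C)C)CCC1 | intermediate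
15 | trimethylsilyl 2-[(1R,7S)-7-(trimethylsilyloxy)cyclohept-2-en-1-yl]acetate | C[Si](C)(C)OC(=O)C[C@@H]1C=CCCC[C@@H]1O[Si](C)(C)C | intermediate
16 | 2-[(1R,7S)-7-hydroxycyclohept-2-en-1-yl]acetic acid | OC(=O)C[C@@H]1C=CCCC[C@@H]1O | intermediate
17 | (3aR,8aS)-3,3a,6,7,8,8a-hexahydro-2H-cyclohepta[b]furan-2-one (enantiomer of 6) | O=C1C[C@@H]2C=CCCC[C@@H]2O1 | intermediate
18 | (3aR,8aS)-3,3a,8,8a-tetrahydro-2H-cyclohepta[b]furan-2,6(7H)-dione | O=C1C[C@@H]2C=CC(=O)CC[C@@H]2O1 | intermediate
19 | 7-[(dimethylamino)methyl] derivative of 18 (enantiomer of 8) | O=C1C[C@@H]2C=CC(=O)[C@@H](CN(C)C)C[C@@H]2O1 | intermediate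
20 | trimethylammonium iodide of 19 | O=C1C[C@@H]2C=CC(=O)[C@@H](C[N+](C)(C)C)C[C@@H]2O1.[I-] | intermediate
21 | (3aR,8aS)-7-methylidene-3,3a,8,8a-tetrahydro-2H-cyclohepta[b]furan-2,6(7H)-dione | O=C1C[C@@H]2C=CC(=O)C(=C)C[C@@H]2O1 | intermediate
22 | (3aS,7R,8aS)-7-methylhexahydro-2H-cyclohepta[b]furan-2,6(3H)-dione (enantiomer of 11) | O=C1C[C@@H]2CCC(=O)[C@H](C)C[C@@H]2O1 | intermediate
23 | (3aS,7R,8aS)-7-methyl-2-oxo-3,3a,4,7,8,8a-hexahydro-2H-cyclohepta[b]furan-6-yl trifluoromethanesulfonate | O=C1C[C@@H]2CC=C(OS(=O)(=O)C(F)(F)F)[C@H](C)C[C@@H]2O1 | intermediate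
24 | 2-methyl-2-vinyl-1,3-dioxolane | C=CC1(C)OCCO1 | starting material
25 | 9-[2-(2-methyl-1,3-dioxolan-2-yl)ethyl]-9-borabicyclo[3.3.1]nonane | CC1(CCB2C3CCCC2CCC3)OCCO1 | intermediate
26 | (3aS,7R,8aS)-7-methyl-6-[2-(2-methyl-1,3-dioxolan-2-yl)ethyl]-3,3a,4,7,8,8a-hexahydro-2H-cyclohepta[b]furan-2-one | O=C1C[C@@H]2CC=C(CCC3(C)OCCO3)[C@H](C)C[C@@H]2O1 | intermediate
27 | (3R,3aS,7R,8aS)-3-acetyl-7-methyl-6-[2-(2-methyl-1,3-dioxolan-2-yl)ethyl]-3,3a,4,7,8,8a-hexahydro-2H-cyclohepta[b]furan-2-one (acetyl cis to H7'; stereolabile) | O=C1[C@@H](C(C)=O)[C@@H]2CC=C(CCC3(C)OCCO3)[C@H](C)C[C@@H]2O1 | intermediate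
28 | (3aR,7S,8aR)-7-methyl-5-methylidenehexahydro-2H-cyclohepta[b]furan-2,6(3H)-dione | O=C1C[C@H]2CC(=C)C(=O)[C@@H](C)C[C@H]2O1 | intermediate
29 | Michael adduct: 27 C-alkylated at C11' by the C13' methylene of 28 (C13' cis to H7'; H5 cis to H7 and H10; C1 and C3 ketones open) | CC(=O)[C@@]1(C[C@@H]2C[C@@H]3CC(=O)O[C@@H]3C[C@H](C)C2=O)C(=O)O[C@H]2C[C@@H](C)C(CCC4(C)OCCO4)=CC[C@@H]12 | intermediate
30 | ketol: 1-hydroxy-3-oxo spiro-pentacycle (OH anti to H5; OH, C14 methyl, C13' and lactone A on one face of the cycloheptane; C11 unsubstituted; C4' as dioxolane) | C1C(=O)O[C@@H]2C[C@H](C)[C@@]3(O)CC(=O)[C@@]4(C[C@@H]3C[C@H]12)C(=O)O[C@H]1C[C@@H](C)C(CCC5(C)OCCO5)=CC[C@H]14 | intermediate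
31 | C1 trimethylsilyl ether of 30 | C1C(=O)O[C@@H]2C[C@H](C)[C@@]3(O[Si](C)(C)C)CC(=O)[C@@]4(C[C@@H]3C[C@H]12)C(=O)O[C@H]1C[C@@H](C)C(CCC5(C)OCCO5)=CC[C@H]14 | intermediate
32 | C3 enol triflate of 31 (C2=C3) | C1C(=O)O[C@@H]2C[C@H](C)[C@@]3(O[Si](C)(C)C)C=C(OS(=O)(=O)C(F)(F)F)[C@@]4(C[C@@H]3C[C@H]12)C(=O)O[C@H]1C[C@@H](C)C(CCC5(C)OCCO5)=CC[C@H]14 | intermediate
33 | 11-[(dimethylamino)methyl] derivative of 32 (aminomethyl drawn cis to H7; the centre is lost on elimination) | CN(C)C[C@H]1C(=O)O[C@@H]2C[C@H](C)[C@@]3(O[Si](C)(C)C)C=C(OS(=O)(=O)C(F)(F)F)[C@@]4(C[C@@H]3C[C@H]12)C(=O)O[C@H]1C[C@@H](C)C(CCC5(C)OCCO5)=CC[C@H]14 | intermediate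
34 | trimethylammonium iodide of 33 | C[N+](C)(C)C[C@H]1C(=O)O[C@@H]2C[C@H](C)[C@@]3(O[Si](C)(C)C)C=C(OS(=O)(=O)C(F)(F)F)[C@@]4(C[C@@H]3C[C@H]12)C(=O)O[C@H]1C[C@@H](C)C(CCC5(C)OCCO5)=CC[C@H]14.[I-] | intermediate
35 | C11(13)-methylene lactone of 32 | C=C1C(=O)O[C@@H]2C[C@H](C)[C@@]3(O[Si](C)(C)C)C=C(OS(=O)(=O)C(F)(F)F)[C@@]4(C[C@@H]3C[C@H]12)C(=O)O[C@H]1C[C@@H](C)C(CCC5(C)OCCO5)=CC[C@H]14 | intermediate
36 | 3-(1-ethoxyvinyl) diene from 35 | C=C1C(=O)O[C@@H]2C[C@H](C)[C@@]3(O[Si](C)(C)C)C=C(C(=C)OCC)[C@@]4(C[C@@H]3C[C@H]12)C(=O)O[C@H]1C[C@@H](C)C(CCC5(C)OCCO5)=CC[C@H]14 | intermediate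
37 | CNP0195550.1 | C=C1C(=O)O[C@@H]2C[C@H](C)[C@@]3(O)C=C(C(C)=O)[C@@]4(C[C@@H]3C[C@H]12)C(=O)O[C@H]1C[C@@H](C)C(CCC(C)=O)=CC[C@H]14 | target

**Totals**

Total step count: 19. Longest linear sequence: 14 steps (1, 2, 8–14, 15–19).

**Steps most likely to fail**

Step 15. Two processes threaten it. The amide base may remove H5 instead of an acetyl proton, which leads to retro-Michael loss of the β-keto lactone or to epimerisation at C5/C10. The aldol may also close through the lower face and give the cis-fused ketol. The fallback sets out from 29, isolated after the Michael stage alone, and comes back at 30. The acetyl group is trapped at −78 °C (LiHMDS with TMSCl present) as the trimethylsilyl enol ether F1. NBS converts it into the bromomethyl ketone F2. SmI2 in THF at −78 °C then generates the samarium(III) enolate regiospecifically under non-basic conditions, and an intramolecular Reformatsky-type addition to the C1 ketone through a chelated transition state closes the ring.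

Step 4 (and its twin, step 9). Hydrogen abstraction may be unselective between the C1 methylene and the tertiary C7–H, or the peroxide may be trapped at the inner allyl terminus, giving the transposed enone. The fallback sets out from 6 and comes back at 7 (the same applies from 17 to 18). A Riley oxidation (SeO2 cat., t-BuOOH, CH2Cl2) proceeds by an ene reaction and [2,3]-shift, which returns oxygen to the methylene carbon with the alkene in place, giving the allylic alcohol F3. Dess–Martin periodinane then oxidises it to the enone.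

Step 19. Oxidative addition or transmetalation may be slow at the alkenyl triflate flanked by the spiro quaternary carbon, so that triflate hydrolysis and protodestannylation compete. The fallback sets out from 35 and comes back at 37. A Nozaki–Hiyama–Kishi coupling with acetaldehyde (CrCl2, NiCl2 cat., DMF) gives the secondary allylic alcohol F4 (either carbinol epimer). Dess–Martin oxidation gives the protected enone F5, and 1 M HCl in THF removes the silyl ether and the dioxolane.

**Further compounds**

F1 | step 15 | trimethylsilyl enol ether of the acetyl group of 29 | C=C(O[Si](C)(C)C)[C@@]1(C[C@@H]2C[C@@H]3CC(=O)O[C@@H]3C[C@H](C)C2=O)C(=O)O[C@H]2C[C@@H](C)C(CCC4(C)OCCO4)=CC[C@@H]12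
F2 | step 15 | bromomethyl ketone from F1 | BrCC(=O)[C@@]1(C[C@@H]2C[C@@H]3CC(=O)O[C@@H]3C[C@H](C)C2=O)C(=O)O[C@H]2C[C@@H](C)C(CCC4(C)OCCO4)=CC[C@@H]12
F3 | step 4 | (3aS,8aR)-6-hydroxy-3,3a,6,7,8,8a-hexahydro-2H-cyclohepta[b]furan-2-one (carbinol epimers) | O=C1C[C@H]2C=CC(O)CC[C@H]2O1
F4 | step 19 | 3-(1-hydroxyethyl) allylic alcohol from 35 (carbinol epimers) | C=C1C(=O)O[C@@H]2C[C@H](C)[C@@]3(O[Si](C)(C)C)C=C(C(C)O)[C@@]4(C[C@@H]3C[C@H]12)C(=O)O[C@H]1C[C@@H](C)C(CCC5(C)OCCO5)=CC[C@H]14
F5 | step 19 | 3-acetyl enone with C1 silyl ether and C4' dioxolane | C=C1C(=O)O[C@@H]2C[C@H](C)[C@@]3(O[Si](C)(C)C)C=C(C(C)=O)[C@@]4(C[C@@H]3C[C@H]12)C(=O)O[C@H]1C[C@@H](C)C(CCC5(C)OCCO5)=CC[C@H]14
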